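**Retrosynthetic overview**
- Target ⇐ removal of two silyl ethers and one acetonide; the C4 and C8 angelates are put on late by Yamaguchi esterification, the C1 angelate early by Mitsunobu inversion.
- C8 carbinol ⇐ hydroxyl-directed anti reduction of a β-hydroxy enone, so the bought C10 centre sets C8.
- Key disconnection C8–C9: light-driven decatungstate/nickel union of the formyl C–H of a ring enal with 2-[(2S)-oxiran-2-yl]propan-2-ol (from methyl (S)-glycidate).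
- Ring enal ⇐ (R)-carvone: allylic chlorination then N-oxide oxidation (C8), α'-silyloxylation (C6), Luche/Mitsunobu (C1), OsO4 then oxidation (C2-OH, C3=O), Rubottom (C4-O).
- Ring order: the single carbocycle is bought intact in carvone; no ring-forming step (only a temporary dioxolane).

Assumption: methyl (S)-glycidate is taken as an inexpensive commercial enantiopure building block.
Locants: ring carbons keep carvone numbering C1–C6; side chain is C7(=CH2), C8, C9, C10, C11. TBS = tert-butyldimethylsilyl, TES = triethylsilyl, angelate = (2Z)-2-methylbut-2-enoate.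

Step 1
Reactants: 1 (R)-carvone
Product: 2 (5R)-5-(3-chloroprop-1-en-2-yl)-2-methylcyclohex-2-en-1-one
Conditions: Ca(OCl)2, CO2 (s), CH2Cl2/H2O, 0 °C
Reagents that add atoms: calcium hypochlorite ([Ca+2].[O-]Cl.[O-]Cl)
Why: Ene-type allylic chlorination by HOCl attacks only the electron-rich 1,1-disubstituted isopropenyl alkene (the conjugated ring alkene is inert) and leaves C5 untouched.

Step 2
Reactants: 2 (5R)-5-(3-chloroprop-1-en-2-yl)-2-methylcyclohex-2-en-1-one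
Product: 4 (5S,6S)-6-(TBSO)-5-(3-chloroprop-1-en-2-yl)-2-methylcyclohex-2-en-1-one, via silyl dienol ether 3 (not isolated)
Conditions: LiN(iPr)2, THF, −78 °C; TBSOTf; then DMDO, acetone/CH2Cl2, −78 → 23 °C
Reagents that add atoms: tert-butyldimethylsilyl triflate (CC(C)(C)[Si](C)(C)OS(=O)(=O)C(F)(F)F); dimethyldioxirane (CC1(C)OO1)
Why: Kinetic C6 deprotonation and O-silylation followed by Rubottom oxidation (enol-ether epoxidation, then 1,4-silyl shift) place the silyloxy group at C6 anti to the C5 substituent, the chloromethyl-bearing alkene being too electron-poor to compete.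

Step 3
Reactants: 4 (5S,6S)-6-(TBSO)-5-(3-chloroprop-1-en-2-yl)-2-methylcyclohex-2-en-1-one
Product: 5 (1S,5S,6S)-6-(TBSO)-5-(3-chloroprop-1-en-2-yl)-2-methylcyclohex-2-en-1-ol
Conditions: NaBH4, CeCl3·7H2O, MeOH, −78 °C
Reagents that add atoms: none
Why: Luche 1,2-reduction with axial hydride delivery, as for carvone itself, gives the pseudo-equatorial C1 alcohol cis to the C5 side chain and trans to the C6 silyl ether.

Step 4
Reactants: 5 (1S,5S,6S)-6-(TBSO)-5-(3-chloroprop-1-en-2-yl)-2-methylcyclohex-2-en-1-ol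
Product: 6 (1R,5S,6S)-6-(TBSO)-5-(3-chloroprop-1-en-2-yl)-2-methylcyclohex-2-en-1-yl angelate
Conditions: angelic acid, PPh3, DIAD, toluene, 0 → 23 °C
Reagents that add atoms: angelic acid (C/C=C(/C)C(=O)O)
Why: Mitsunobu esterification inverts C1 by SN2 attack of angelate on the activated allylic alcohol, and because the acid is the nucleophile and never an activated acyl donor the Z alkene cannot isomerise to tiglate.

Step 5
Reactants: 6 (1R,5S,6S)-6-(TBSO)-5-(3-chloroprop-1-en-2-yl)-2-methylcyclohex-2-en-1-yl angelate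
Product: 7 (1R,5S,6S)-6-(TBSO)-2-methyl-5-(3-oxoprop-1-en-2-yl)cyclohex-2-en-1-yl angelate
Conditions: Me3NO, NaI (cat.), DMSO, 23 °C
Reagents that add atoms: trimethylamine N-oxide (C[N+](C)(C)[O-])
Why: Ganem-type N-oxide oxidation (iodide-relayed SN2 on the primary allylic chloride, then collapse of the alkoxyammonium salt) gives the 2-substituted acrolein without touching ester or silyl ether.

Step 6
Reactants: 7 (1R,5S,6S)-6-(TBSO)-2-methyl-5-(3-oxoprop-1-en-2-yl)cyclohex-2-en-1-yl angelate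
Product: 8 (1S,2S,3S,5S,6S)-6-(TBSO)-2,3-dihydroxy-2-methyl-5-(3-oxoprop-1-en-2-yl)cyclohexyl angelate
Conditions: OsO4 (5 mol%), NMO, acetone/H2O, 0 °C
Reagents that add atoms: osmium tetroxide (O=[Os](=O)(=O)=O); N-methylmorpholine N-oxide (C[N+]1([O-])CCOCC1); water (O)
Why: Upjohn dihydroxylation hits the only electron-rich alkene (enal and angelate alkenes are conjugated and deactivated) on the face anti to the pseudo-axial C1 angelate, setting C2-OH cis to the side chain.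

Step 7
Reactants: 8 (1S,2S,3S,5S,6S)-6-(TBSO)-2,3-dihydroxy-2-methyl-5-(3-oxoprop-1-en-2-yl)cyclohexyl angelate
Product: 9 (1S,2R,5S,6S)-6-(TBSO)-2-hydroxy-2-methyl-3-oxo-5-(3-oxoprop-1-en-2-yl)cyclohexyl angelate
Conditions: Dess–Martin periodinane, CH2Cl2, 0 → 23 °C
Reagents that add atoms: none
Why: Dess–Martin oxidation converts the only secondary alcohol into the C3 ketone; the tertiary C2-OH cannot be oxidised and, C2 having no hydrogen, the β-acyloxy ketone cannot eliminate.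

Step 8
Reactants: 9 (1S,2R,5S,6S)-6-(TBSO)-2-hydroxy-2-methyl-3-oxo-5-(3-oxoprop-1-en-2-yl)cyclohexyl angelate
Product: 11 (1S,2R,4R,5S,6S)-6-(TBSO)-2-methyl-3-oxo-5-(3-oxoprop-1-en-2-yl)-2,4-bis(TESO)cyclohexyl angelate, via bis-silyl enol ether 10 (not isolated)
Conditions: TESOTf, Et3N, CH2Cl2, −78 → 0 °C; then DMDO, acetone, −78 → 0 °C
Reagents that add atoms: triethylsilyl triflate (CC[Si](CC)(CC)OS(=O)(=O)C(F)(F)F); dimethyldioxirane (CC1(C)OO1)
Why: Soft enolisation can only go towards C4 (C2 is quaternary) and caps the tertiary alcohol, then Rubottom oxidation delivers oxygen anti to the pseudo-axial C2-OTES and the C5 side chain (trans-diequatorial C4/C5, also the thermodynamic epimer), the silyl shift leaving no free hydroxyl next to the aldehyde.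

Step 9
Reactants: 12 methyl (2S)-oxirane-2-carboxylate
Product: 13 2-[(2S)-oxiran-2-yl]propan-2-ol
Conditions: MeMgBr (2.1 equiv), THF, −78 °C; aq NH4Cl
Reagents that add atoms: methylmagnesium bromide (C[Mg]Br)
Why: Double Grignard addition to the ester at −78 °C, where the epoxide is inert, keeps the bought stereocentre intact.

Step 10
Reactants: 11 (1S,2R,4R,5S,6S)-6-(TBSO)-2-methyl-3-oxo-5-(3-oxoprop-1-en-2-yl)-2,4-bis(TESO)cyclohexyl angelate; 13 2-[(2S)-oxiran-2-yl]propan-2-ol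
Product: 15 (1S,2R,4R,5S,6S)-6-(TBSO)-5-[(5S)-5,6-dihydroxy-6-methyl-3-oxohept-1-en-2-yl]-2-methyl-3-oxo-2,4-bis(TESO)cyclohexyl angelate, via iodohydrin 14 (not isolated)
Conditions: (Bu4N)4[W10O32] (2 mol%), NiBr2·(MeOCH2CH2OMe) (10 mol%), 4,4'-di-tert-butyl-2,2'-bipyridine (12 mol%), LiI (20 mol%), 2,4,6-collidinium triflate (20 mol%), MeCN/acetone, 390 nm LEDs, 23 °C
Reagents that add atoms: none
Why: Proposed new method: decatungstate/nickel formal hydroacylation of a terminal epoxide – iodide and the collidinium proton open 13 at its CH2 terminus to iodohydrin 14 without touching the carbinol centre, photoexcited decatungstate abstracts the formyl hydrogen of 11 to give a σ-acyl radical that is captured by bipyridine-ligated zerovalent nickel, the acylnickel takes up the primary alkyl iodide by halogen abstraction and radical rebound, reductive elimination from trivalent nickel forms the C8–C9 bond, and reduced decatungstate returns monovalent nickel to the zerovalent state while releasing HI for the next epoxide opening (redox-neutral, catalytic in iodide); the closest known reactions are decatungstate/nickel acylation of organic halides with aldehydes and iodide-relayed nickel coupling of epoxides with aryl halides.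

Step 11
Reactants: 15 (1S,2R,4R,5S,6S)-6-(TBSO)-5-[(5S)-5,6-dihydroxy-6-methyl-3-oxohept-1-en-2-yl]-2-methyl-3-oxo-2,4-bis(TESO)cyclohexyl angelate
Product: 16 (1S,2R,4R,5S,6S)-6-(TBSO)-2-methyl-3-oxo-2,4-bis(TESO)-5-[(3S,5S)-3,5,6-trihydroxy-6-methylhept-1-en-2-yl]cyclohexyl angelate
Conditions: Me4NBH(OAc)3, MeCN/AcOH, −35 °C
Reagents that add atoms: none
Why: Evans–Saksena reduction delivers hydride intramolecularly from the borate bound to C10-OH through a chair six-membered transition state, giving the 1,3-anti diol (C8 S); the ring ketone has no free neighbouring hydroxyl and is not reduced.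

Step 12
Reactants: 16 (1S,2R,4R,5S,6S)-6-(TBSO)-2-methyl-3-oxo-2,4-bis(TESO)-5-[(3S,5S)-3,5,6-trihydroxy-6-methylhept-1-en-2-yl]cyclohexyl angelate
Product: 18 (1S,2R,4R,5R,6S)-6-(TBSO)-4-hydroxy-5-{(3S)-3-hydroxy-4-[(4S)-2,2,5,5-tetramethyl-1,3-dioxolan-4-yl]but-1-en-2-yl}-2-methyl-3-oxo-2-(TESO)cyclohexyl angelate, via acetonide 17 (not isolated)
Conditions: Me2C(OMe)2, PPTS (cat.), acetone, 23 °C; then MeOH, 0 °C
Reagents that add atoms: 2,2-dimethoxypropane (COC(C)(C)OC)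
Why: Thermodynamic acetalisation gives the five-membered dioxolane of the 1,2-diol rather than the strained acetonide of the anti-1,3-diol, and PPTS/MeOH then cleaves only the secondary TES ether (tertiary TES and TBS ethers are much slower).

Step 13
Reactants: 18 (1S,2R,4R,5R,6S)-6-(TBSO)-4-hydroxy-5-{(3S)-3-hydroxy-4-[(4S)-2,2,5,5-tetramethyl-1,3-dioxolan-4-yl]but-1-en-2-yl}-2-methyl-3-oxo-2-(TESO)cyclohexyl angelate
Product: 19 (1S,2R,4R,5R,6S)-6-(TBSO)-2-methyl-3-oxo-5-{(3S)-3-(angeloyloxy)-4-[(4S)-2,2,5,5-tetramethyl-1,3-dioxolan-4-yl]but-1-en-2-yl}-2-(TESO)cyclohexane-1,4-diyl bisangelate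
Conditions: angelic acid, 2,4,6-trichlorobenzoyl chloride, Et3N, toluene, 23 → 75 °C
Reagents that add atoms: angelic acid (C/C=C(/C)C(=O)O)
Why: DMAP-free Yamaguchi esterification acylates the two free secondary alcohols (C4 and C8) without Z to E isomerisation of the angeloyl group, the tertiary silyl ether and the protected diol being inert.

Step 14
Reactants: 19 (1S,2R,4R,5R,6S)-6-(TBSO)-2-methyl-3-oxo-5-{(3S)-3-(angeloyloxy)-4-[(4S)-2,2,5,5-tetramethyl-1,3-dioxolan-4-yl]but-1-en-2-yl}-2-(TESO)cyclohexane-1,4-diyl bisangelate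
Product: 20 CNP0215698.1
Conditions: HF (48% aq), MeCN, 0 → 23 °C
Reagents that add atoms: none
Why: Acidic fluoride cleaves both silyl ethers and hydrolyses the acetonide; the angelates and ketone are stable to it and no base is present that could trigger acyl migration.

**Compound list**
1 | (5R)-2-methyl-5-(prop-1-en-2-yl)cyclohex-2-en-1-one, (R)-carvone | C=C(C)[C@H]1CC(=O)C(C)=CC1 | starting material
2 | (5R)-5-(3-chloroprop-1-en-2-yl)-2-methylcyclohex-2-en-1-one | C=C(CCl)[C@H]1CC(=O)C(C)=CC1 | intermediate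
3 | tert-butyl{[(3R)-3-(3-chloroprop-1-en-2-yl)-6-methylcyclohexa-1,5-dien-1-yl]oxy}dimethylsilane | C=C(CCl)[C@H]1C=C(O[Si](C)(C)C(C)(C)C)C(C)=CC1 | intermediate
4 | (5S,6S)-6-[(tert-butyldimethylsilyl)oxy]-5-(3-chloroprop-1-en-2-yl)-2-methylcyclohex-2-en-1-one | C=C(CCl)[C@H]1[C@H](O[Si](C)(C)C(C)(C)C)C(=O)C(C)=CC1 | intermediate
5 | (1S,5S,6S)-6-[(tert-butyldimethylsilyl)oxy]-5-(3-chloroprop-1-en-2-yl)-2-methylcyclohex-2-en-1-ol | C=C(CCl)[C@H]1[C@H](O[Si](C)(C)C(C)(C)C)[C@@H](O)C(C)=CC1 | intermediate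
6 | (1R,5S,6S)-6-[(tert-butyldimethylsilyl)oxy]-5-(3-chloroprop-1-en-2-yl)-2-methylcyclohex-2-en-1-yl (2Z)-2-methylbut-2-enoate | C=C(CCl)[C@H]1[C@H](O[Si](C)(C)C(C)(C)C)[C@H](OC(=O)/C(C)=C\C)C(C)=CC1 | intermediate
7 | (1R,5S,6S)-6-[(tert-butyldimethylsilyl)oxy]-2-methyl-5-(3-oxoprop-1-en-2-yl)cyclohex-2-en-1-yl (2Z)-2-methylbut-2-enoate | C=C(C=O)[C@H]1[C@H](O[Si](C)(C)C(C)(C)C)[C@H](OC(=O)/C(C)=C\C)C(C)=CC1 | intermediate
8 | (1S,2S,3S,5S,6S)-6-[(tert-butyldimethylsilyl)oxy]-2,3-dihydroxy-2-methyl-5-(3-oxoprop-1-en-2-yl)cyclohexyl (2Z)-2-methylbut-2-enoate | C=C(C=O)[C@H]1[C@H](O[Si](C)(C)C(C)(C)C)[C@H](OC(=O)/C(C)=C\C)[C@@](C)(O)[C@@H](O)C1 | intermediate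
9 | (1S,2R,5S,6S)-6-[(tert-butyldimethylsilyl)oxy]-2-hydroxy-2-methyl-3-oxo-5-(3-oxoprop-1-en-2-yl)cyclohexyl (2Z)-2-methylbut-2-enoate | C=C(C=O)[C@H]1[C@H](O[Si](C)(C)C(C)(C)C)[C@H](OC(=O)/C(C)=C\C)[C@@](C)(O)C(=O)C1 | intermediate
10 | (1S,2R,5S,6S)-6-[(tert-butyldimethylsilyl)oxy]-2-methyl-5-(3-oxoprop-1-en-2-yl)-2,3-bis[(triethylsilyl)oxy]cyclohex-3-en-1-yl (2Z)-2-methylbut-2-enoate | C=C(C=O)[C@H]1[C@H](O[Si](C)(C)C(C)(C)C)[C@H](OC(=O)/C(C)=C\C)[C@@](C)(O[Si](CC)(CC)CC)C(O[Si](CC)(CC)CC)=C1 | intermediate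
11 | (1S,2R,4R,5S,6S)-6-[(tert-butyldimethylsilyl)oxy]-2-methyl-3-oxo-5-(3-oxoprop-1-en-2-yl)-2,4-bis[(triethylsilyl)oxy]cyclohexyl (2Z)-2-methylbut-2-enoate | C=C(C=O)[C@H]1[C@H](O[Si](C)(C)C(C)(C)C)[C@H](OC(=O)/C(C)=C\C)[C@@](C)(O[Si](CC)(CC)CC)C(=O)[C@@H]1O[Si](CC)(CC)CC | intermediate
12 | methyl (2S)-oxirane-2-carboxylate | COC(=O)[C@@H]1CO1 | starting material
13 | 2-[(2S)-oxiran-2-yl]propan-2-ol | CC(C)(O)[C@@H]1CO1 | intermediate
14 | (2R)-1-iodo-3-methylbutane-2,3-diol | IC[C@H](O)C(C)(C)O | intermediate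
15 | (1S,2R,4R,5S,6S)-6-[(tert-butyldimethylsilyl)oxy]-5-[(5S)-5,6-dihydroxy-6-methyl-3-oxohept-1-en-2-yl]-2-methyl-3-oxo-2,4-bis[(triethylsilyl)oxy]cyclohexyl (2Z)-2-methylbut-2-enoate | C=C([C@H]1[C@H](O[Si](C)(C)C(C)(C)C)[C@H](OC(=O)/C(C)=C\C)[C@@](C)(O[Si](CC)(CC)CC)C(=O)[C@@H]1O[Si](CC)(CC)CC)C(=O)C[C@H](O)C(C)(C)O | intermediate
16 | (1S,2R,4R,5S,6S)-6-[(tert-butyldimethylsilyl)oxy]-2-methyl-3-oxo-2,4-bis[(triethylsilyl)oxy]-5-[(3S,5S)-3,5,6-trihydroxy-6-methylhept-1-en-2-yl]cyclohexyl (2Z)-2-methylbut-2-enoate | C=C([C@H]1[C@H](O[Si](C)(C)C(C)(C)C)[C@H](OC(=O)/C(C)=C\C)[C@@](C)(O[Si](CC)(CC)CC)C(=O)[C@@H]1O[Si](CC)(CC)CC)[C@H](C[C@H](O)C(C)(C)O)O | intermediate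
17 | (1S,2R,4R,5S,6S)-6-[(tert-butyldimethylsilyl)oxy]-5-{(3S)-3-hydroxy-4-[(4S)-2,2,5,5-tetramethyl-1,3-dioxolan-4-yl]but-1-en-2-yl}-2-methyl-3-oxo-2,4-bis[(triethylsilyl)oxy]cyclohexyl (2Z)-2-methylbut-2-enoate | C=C([C@H]1[C@H](O[Si](C)(C)C(C)(C)C)[C@H](OC(=O)/C(C)=C\C)[C@@](C)(O[Si](CC)(CC)CC)C(=O)[C@@H]1O[Si](CC)(CC)CC)[C@H](C[C@@H]2OC(C)(C)OC2(C)C)O | intermediate
18 | (1S,2R,4R,5R,6S)-6-[(tert-butyldimethylsilyl)oxy]-4-hydroxy-5-{(3S)-3-hydroxy-4-[(4S)-2,2,5,5-tetramethyl-1,3-dioxolan-4-yl]but-1-en-2-yl}-2-methyl-3-oxo-2-[(triethylsilyl)oxy]cyclohexyl (2Z)-2-methylbut-2-enoate | C=C([C@H]1[C@H](O[Si](C)(C)C(C)(C)C)[C@H](OC(=O)/C(C)=C\C)[C@@](C)(O[Si](CC)(CC)CC)C(=O)[C@@H]1O)[C@H](C[C@@H]2OC(C)(C)OC2(C)C)O | intermediate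
19 | (1S,2R,4R,5R,6S)-6-[(tert-butyldimethylsilyl)oxy]-2-methyl-5-{(3S)-3-{[(2Z)-2-methylbut-2-enoyl]oxy}-4-[(4S)-2,2,5,5-tetramethyl-1,3-dioxolan-4-yl]but-1-en-2-yl}-3-oxo-2-[(triethylsilyl)oxy]cyclohexane-1,4-diyl bis[(2Z)-2-methylbut-2-enoate] | C=C([C@H]1[C@H](O[Si](C)(C)C(C)(C)C)[C@H](OC(=O)/C(C)=C\C)[C@@](C)(O[Si](CC)(CC)CC)C(=O)[C@@H]1OC(=O)/C(C)=C\C)[C@H](C[C@@H]2OC(C)(C)OC2(C)C)OC(=O)/C(C)=C\C | intermediate
20 | CNP0215698.1, (1S,2R,4R,5S,6S)-5-[(3S,5S)-5,6-dihydroxy-6-methyl-3-{[(2Z)-2-methylbut-2-enoyl]oxy}hept-1-en-2-yl]-2,6-dihydroxy-2-methyl-3-oxocyclohexane-1,4-diyl bis[(2Z)-2-methylbut-2-enoate] | C=C([C@H]1[C@H](O)[C@H](OC(=O)/C(C)=C\C)[C@@](C)(O)C(=O)[C@@H]1OC(=O)/C(C)=C\C)[C@H](C[C@H](O)C(C)(C)O)OC(=O)/C(C)=C\C | target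

**Step count and risks**
Total: 14 steps. Longest linear sequence: 13 steps (1 → 20 through steps 1–8 and 10–14); step 9 makes the epoxide.

Most likely to fail, first: step 10, the proposed new coupling. The alkyl or acyl radical may add to the 2-substituted acrolein unit, decatungstate may abstract other hydridic C–H bonds, and the β-hydroxy enone may close by oxa-Michael addition. The fallback uses known chemistry and sets out from 11 and 13. The epoxide 13 is opened with LiI/AcOH in THF and the iodohydrin 14 is isolated. Aldehyde 11 is oxidised (NaClO2, NaH2PO4, 2-methylbut-2-ene, t-BuOH/H2O) to the acrylic acid F1. F1 is converted with 2,2'-dipyridyl disulfide and PPh3 into the S-pyridin-2-yl thioester F2. F2 and 14 are joined by the known nickel-catalysed reductive ketone synthesis from thioesters and alkyl iodides (NiCl2·(MeOCH2CH2OMe), 4,4'-di-tert-butyl-2,2'-bipyridine, Zn, DMA, 0 → 23 °C), which returns to the route at 15.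

Second: step 4, the Mitsunobu inversion at C1. The adjacent C6 silyl ether may slow SN2 attack by the weakly acidic angelic acid and favour SN2' attack or elimination. The fallback sets out from 5. Mitsunobu reaction with the more acidic 4-nitrobenzoic acid (PPh3, DIAD, THF) gives the inverted 4-nitrobenzoate F3. K2CO3 in MeOH at 0 °C frees the C1-epimeric allylic alcohol F4. Yamaguchi esterification with angelic acid (retention) then returns to the route at 6.

Third: step 12, where a 1,3-acetonide across C8/C10 or loss of the tertiary TES group could compete. The fallback drops the acetonide and sets out from 16. PPTS in MeOH at 0 °C removes only the secondary TES ether and gives the tetraol F5. Yamaguchi angeloylation with 2.2 equivalents of mixed anhydride at 40 °C acylates the α-ketol and allylic hydroxyls, relying on the hindrance of the C10 hydroxyl next to the tertiary carbinol, and gives the trisangelate F6. Aqueous HF in MeCN then returns to the route at 20.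

**Further compounds**
F1 | step 10 | 2-[(1S,2R,4R,5S,6S)-6-[(tert-butyldimethylsilyl)oxy]-5-(angeloyloxy)-4-methyl-3-oxo-2,4-bis[(triethylsilyl)oxy]cyclohexyl]prop-2-enoic acid (formyl group of 11 oxidised to CO2H) | C=C(C(=O)O)[C@H]1[C@H](O[Si](C)(C)C(C)(C)C)[C@H](OC(=O)/C(C)=C\C)[C@@](C)(O[Si](CC)(CC)CC)C(=O)[C@@H]1O[Si](CC)(CC)CC
F2 | step 10 | S-pyridin-2-yl thioester of F1 | C=C(C(=O)Sc1ccccn1)[C@H]2[C@H](O[Si](C)(C)C(C)(C)C)[C@H](OC(=O)/C(C)=C\C)[C@@](C)(O[Si](CC)(CC)CC)C(=O)[C@@H]2O[Si](CC)(CC)CC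
F3 | step 4 | (1R,5S,6S)-6-[(tert-butyldimethylsilyl)oxy]-5-(3-chloroprop-1-en-2-yl)-2-methylcyclohex-2-en-1-yl 4-nitrobenzoate | C=C(CCl)[C@H]1[C@H](O[Si](C)(C)C(C)(C)C)[C@H](OC(=O)c2ccc(cc2)[N+](=O)[O-])C(C)=CC1
F4 | step 4 | (1R,5S,6S)-6-[(tert-butyldimethylsilyl)oxy]-5-(3-chloroprop-1-en-2-yl)-2-methylcyclohex-2-en-1-ol | C=C(CCl)[C@H]1[C@H](O[Si](C)(C)C(C)(C)C)[C@H](O)C(C)=CC1
F5 | step 12 | (1S,2R,4R,5R,6S)-6-[(tert-butyldimethylsilyl)oxy]-4-hydroxy-2-methyl-3-oxo-2-[(triethylsilyl)oxy]-5-[(3S,5S)-3,5,6-trihydroxy-6-methylhept-1-en-2-yl]cyclohexyl (2Z)-2-methylbut-2-enoate | C=C([C@H]1[C@H](O[Si](C)(C)C(C)(C)C)[C@H](OC(=O)/C(C)=C\C)[C@@](C)(O[Si](CC)(CC)CC)C(=O)[C@@H]1O)[C@H](C[C@H](O)C(C)(C)O)O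
F6 | step 12 | (1S,2R,4R,5R,6S)-6-[(tert-butyldimethylsilyl)oxy]-5-[(3S,5S)-5,6-dihydroxy-6-methyl-3-{[(2Z)-2-methylbut-2-enoyl]oxy}hept-1-en-2-yl]-2-methyl-3-oxo-2-[(triethylsilyl)oxy]cyclohexane-1,4-diyl bis[(2Z)-2-methylbut-2-enoate] | C=C([C@H]1[C@H](O[Si](C)(C)C(C)(C)C)[C@H](OC(=O)/C(C)=C\C)[C@@](C)(O[Si](CC)(CC)CC)C(=O)[C@@H]1OC(=O)/C(C)=C\C)[C@H](C[C@H](O)C(C)(C)O)OC(=O)/C(C)=C\C
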